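Do not read a percentage of target as dissolved target: each reading counts target in all its forms, free or not, so a steady yield says nothing yet about the free concentration.

| flask | substrate | remark | time |
|---|---|---|---|
| blue | 0.038 M | run made earlier |  |
| amber | 0.31 M | run made earlier |  |
| south-west | 0.030 M |  | 10 min |
| north | 0.060 M |  | 10 min |
| west | 0.12 M |  | 10 min |
| south-east | 0.25 M |  | 10 min |

| run | time / min | target / % |
|---|---|---|
| blue | 1.33 | 20.7 |
| blue | 2.50 | 40.9 |
| blue | 4.00 | 59.0 |
| blue | 5.00 | 67.3 |
| amber | 1.33 | 21.5 |
| amber | 2.50 | 41.2 |
| amber | 4.00 | 58.9 |
| amber | 5.00 | 67.1 |

(standard deviation of a reading: 0.5 percentage points)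

- [target] (only what is free in solution) at the end for south-west, north, west, south-east, in this order
- how the row runs (falls all the way / rises, then falls / falls, then rises / rises all the way / hardly changes)

- a reading or a percentage of target counts all its forms, free or not
- the concentration of target that is asked is that of its free form alone
- "hardly changes" means that all values lie within two and a half points (for a concentration: within two and a half percent of the largest)

Open the ledger on the charge of substrate, the limiting reagent. First entry: at 5.00 min target stands at 67.3% in blue and 67.1% in amber, although the amber charge is 8.16 times the blue one, so freeze the yield as a fraction of the charge. Second entry: the shortfall, 32.7% of the blue charge at that time, is not yet target. Between 4.00 min and 5.00 min it decays with an apparent rate constant k of 0.226 min⁻¹ in blue and 0.223 min⁻¹ in amber. That is faster than the 0.174 min⁻¹ averaged over the first 1.33 min of blue, so target lags, and part of the shortfall sits in some unseen stock.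

Third entry: run the blue tail on at that k to 10 min. The shortfall shrinks and leaves Y = 89.4%, the ten-minute yield, the share of the charge that is target in any form. Fourth entry: multiply Y by each charge, which gives 0.0268 M, 0.0537 M, 0.107 M and 0.224 M. The last entry, free against not free, stays open: the amber reading of 0.208 M at 5.00 min counts all forms too. Book the row as target in all forms, free or not.

The forecast gives 0.027 M, 0.054 M, 0.108 M and 0.225 M for free target, rises all the way, on the words “I therefore take free ≈ total”, whereas this ledger books its row for target in all forms.

The flasks give 0.0265 M, 0.0440 M, 0.0441 M and 0.0442 M, rises all the way.

    intermediate B → target (k = 0.00750 s⁻¹)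
    substrate ⇌ intermediate B (K = 2.70, k = 0.0220 s⁻¹)
    substrate ⇌ intermediate A (K = 0.610, k = 0.00340 s⁻¹)
    crystals ⇌ target, rate k4*(cs4 - [target]) while solid is left; crystals form when [target] > cs4 (solubility = 44.0 mM, k = 0.520 s⁻¹)

South-west holds target at 88.2% of its charge against Y of 89.4%, with crystals at 0%. In north, free target plus crystals comes to 0.0529 M against Y times the charge, 0.0537 M. Exchange between crystals and target has a half-life of 0.0222 min, far shorter than the 1.5 min half-life of intermediate B passing into target in south-west. South-east stands at 0.0442 M free against a solubility of 0.0440 M, with crystals at 70.5% of its charge.

Readings and results are calculated for substances that don't exist; noise was put on by code.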